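## Retrosynthetic overview

- Ring A is the hydroxy/formyl/prenyl benzene and ring B the methyl-bearing benzene (C1′ carries the ketone, C5′ the O–CH2 oxygen, C6′ the O–CH oxygen). Ring C is the 1,4-dioxane, and its stereocentre is a CH bound to O6′, to the ring CH2–O5′ and to C(CH3)2OH. That carbon is the central carbon of a 2-aryloxypropane-1,3-diol whose two CH2OH arms differ only once one of them is tied to C5′, and the strategy rests on this.
- Last C–C bond: the ketone carbon–ring A bond is made by a Kotali reaction (Pb(OAc)4) of the N-acylhydrazone from a ring B hydrazide and a ring A salicylaldehyde. The aroyl group replaces the ring A hydroxyl next to the prenyl group; desilylation follows.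
- Ring B hydrazide: from the (S)-2-hydroxymethyl-1,4-benzodioxane ester by CH2OH → CO2Me → C(CH3)2OH and aryl CO2tBu → CO2H → CONHNH2.
- Ring C is the only ring formed (rings A and B are bought). It is closed by an enantioselective palladium C5′–O coupling of the prochiral diol, which is made from 5-methylsalicylic acid by bromination, tert-butyl esterification, O-alkylation with diethyl bromomalonate and NaBH4 reduction.
- Ring A aldehyde: from 2,6-dihydroxybenzaldehyde by mono-allylation, silylation, Claisen rearrangement and cross-metathesis.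

Key step: step 5

Assumption: the sense of induction of the spiro ligand SDP(O) on this ester-substituted diol is taken to follow that of unsubstituted 2-(2-bromophenoxy)propane-1,3-diols; (R)-SDP(O) is assumed to be the ligand enantiomer that delivers the S alcohol.

## Route

Step 1
Reactants: 1 5-methylsalicylic acid
Product: 2 3-bromo-2-hydroxy-5-methylbenzoic acid
Conditions: Br2 (1.05 equiv), AcOH, rt
Reagents that add atoms: bromine, BrBr
Why: Electrophilic aromatic bromination directed by the hydroxyl; the para position carries the methyl group and one ortho position the carboxyl, so only C3 is open.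

Step 2
Reactants: 2 3-bromo-2-hydroxy-5-methylbenzoic acid
Product: 3 tert-butyl 3-bromo-2-hydroxy-5-methylbenzoate
Conditions: Me2NCH(OtBu)2 (4 equiv), toluene, 80 °C
Reagents that add atoms: N,N-dimethylformamide di-tert-butyl acetal, CN(C)C(OC(C)(C)C)OC(C)(C)C
Why: Amide-acetal esterification alkylates the carboxylate selectively, and the flanked, hydrogen-bonded phenol should stay free; the tert-butyl ester is chosen because it resists lactonisation with the diol arms in step 5.

Step 3
Reactants: 3 tert-butyl 3-bromo-2-hydroxy-5-methylbenzoate; 4 diethyl bromomalonate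
Product: 5 diethyl 2-[2-bromo-6-(tert-butoxycarbonyl)-4-methylphenoxy]propanedioate
Conditions: K2CO3 (2 equiv), DMF, 50 °C
Reagents that add atoms: none
Why: Williamson etherification (SN2) with a doubly activated bromide that reacts even with 2,6-disubstituted phenoxides; both ortho positions and the para position of the phenoxide are substituted, so C-alkylation cannot compete.

Step 4
Reactants: 5 diethyl 2-[2-bromo-6-(tert-butoxycarbonyl)-4-methylphenoxy]propanedioate
Product: 7 tert-butyl 3-bromo-2-[(1,3-dihydroxypropan-2-yl)oxy]-5-methylbenzoate, via hydroxy ester 6 (not isolated)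
Conditions: NaBH4 (4 equiv), EtOH/THF, 0 °C → rt
Reagents that add atoms: none
Why: Borohydride reduction of the two α-aryloxy ethyl esters, which the α-oxygen activates, while the hindered aryl tert-butyl ester and the aryl bromide are inert to NaBH4.

Step 5
Reactants: 7 tert-butyl 3-bromo-2-[(1,3-dihydroxypropan-2-yl)oxy]-5-methylbenzoate
Product: 8 tert-butyl (3S)-3-(hydroxymethyl)-7-methyl-2,3-dihydro-1,4-benzodioxine-5-carboxylate
Conditions: Pd(OAc)2 (5 mol%), (R)-SDP(O) [7-(diphenylphosphanyl)-7′-(diphenylphosphoryl)-2,2′,3,3′-tetrahydro-1,1′-spirobi[indene]] (7.5 mol%), Cs2CO3 (1.5 equiv), toluene, 60 °C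
Reagents that add atoms: none
Why: Zerovalent palladium, formed in the flask from Pd(OAc)2 and the phosphine, inserts into the C5′–Br bond; Cs2CO3 then delivers one hydroxymethyl arm as a palladium alkoxide and C–O reductive elimination releases the aryl ether (Buchwald–Hartwig-type etherification). The closest known reaction type is the palladium-catalysed enantioselective desymmetrising intramolecular aryl C–O coupling of 2-(2-haloaryloxy)propane-1,3-diols to 2-hydroxymethyl-1,4-benzodioxanes, of which 7 is a ring-substituted member. Ring C closes as a six-membered ring by reductive elimination from a seven-membered oxapalladacycle, the new bond being C5′–O. The new stereocentre is set by the chiral ligand alone, which selects between the two enantiotopic CH2OH groups (catalyst control, no substrate stereocentre); the S alcohol is needed because the later change of CH2OH into C(CH3)2OH reverses the CIP order and gives the R centre of the target. The step needs enantiotopic-group selectivity (ligand), regioselectivity (already fixed, since O6′ is bonded to the CH before the ring exists) and chemoselectivity for C–O reductive elimination over β-hydride elimination and over lactonisation, the latter being blocked by the hindered tert-butyl ester.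

Step 6
Reactants: 8 tert-butyl (3S)-3-(hydroxymethyl)-7-methyl-2,3-dihydro-1,4-benzodioxine-5-carboxylate
Product: 10 (2R)-8-(tert-butoxycarbonyl)-6-methyl-2,3-dihydro-1,4-benzodioxine-2-carboxylic acid, via formyl benzodioxane 9 (not isolated)
Conditions: TEMPO (0.2 equiv), PhI(OAc)2 (2.5 equiv), MeCN/H2O 1:1, rt
Reagents that add atoms: water, O
Why: Oxoammonium (TEMPO/PhI(OAc)2) oxidation of the primary alcohol through the aldehyde and its hydrate under weakly acidic, base-free conditions, so the α-aryloxy centre is not enolised; the descriptor changes to R only through the change in CIP priorities.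

Step 7
Reactants: 10 (2R)-8-(tert-butoxycarbonyl)-6-methyl-2,3-dihydro-1,4-benzodioxine-2-carboxylic acid
Product: 11 8-tert-butyl 2-methyl (2R)-6-methyl-2,3-dihydro-1,4-benzodioxine-2,8-dicarboxylate
Conditions: TMSCHN2 (1.5 equiv), toluene/MeOH 4:1, 0 °C → rt
Reagents that add atoms: (trimethylsilyl)diazomethane, C[Si](C)(C)C=[N+]=[N-]
Why: Diazoalkane O-methylation of the carboxylic acid under neutral conditions, with no base at the epimerisable α-centre.

Step 8
Reactants: 11 8-tert-butyl 2-methyl (2R)-6-methyl-2,3-dihydro-1,4-benzodioxine-2,8-dicarboxylate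
Product: 12 (3R)-3-(methoxycarbonyl)-7-methyl-2,3-dihydro-1,4-benzodioxine-5-carboxylic acid
Conditions: TFA/CH2Cl2 1:3, 0 °C → rt
Reagents that add atoms: none
Why: Acidolysis of the tert-butyl ester with loss of isobutylene, done before the acid-sensitive tertiary alcohol exists; the methyl ester, the aryl ethers and the stereocentre are stable to acid.

Step 9
Reactants: 12 (3R)-3-(methoxycarbonyl)-7-methyl-2,3-dihydro-1,4-benzodioxine-5-carboxylic acid
Product: 14 (3R)-3-(2-hydroxypropan-2-yl)-7-methyl-2,3-dihydro-1,4-benzodioxine-5-carboxylic acid, via methyl ketone 13 (not isolated)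
Conditions: MeMgBr (4.5 equiv), THF, −78 → 0 °C; aq. NH4Cl, then pH 3
Reagents that add atoms: methylmagnesium bromide, C[Mg]Br
Why: Double Grignard addition to the activated α-aryloxy methyl ester; the first equivalent turns the aryl acid into its magnesium carboxylate, which does not add the reagent at these temperatures, and addition at low temperature should outrun α-deprotonation so the stereocentre is kept.

Step 10
Reactants: 14 (3R)-3-(2-hydroxypropan-2-yl)-7-methyl-2,3-dihydro-1,4-benzodioxine-5-carboxylic acid
Product: 16 (3R)-3-(2-hydroxypropan-2-yl)-7-methyl-2,3-dihydro-1,4-benzodioxine-5-carbohydrazide, via acyl imidazolide 15 (not isolated)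
Conditions: CDI (1.2 equiv), THF, rt; then N2H4·H2O (5 equiv), 0 °C → rt
Reagents that add atoms: hydrazine monohydrate, NN.O; 1,1′-carbonyldiimidazole, O=C(n1ccnc1)n1ccnc1 (its imidazol-1-yl group stays only in 15)
Why: Carboxyl activation as the N-acylimidazole followed by acyl substitution with hydrazine; the tertiary alcohol does not react with CDI at room temperature and excess hydrazine suppresses diacylation.

Step 11
Reactants: 17 2,6-dihydroxybenzaldehyde; 18 allyl bromide (1.0 equiv)
Product: 19 2-hydroxy-6-(prop-2-en-1-yloxy)benzaldehyde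
Conditions: K2CO3 (1.05 equiv), acetone, reflux
Reagents that add atoms: none
Why: Williamson mono-etherification; the two hydroxyls are equivalent by symmetry, and after the first alkylation the remaining one is held in a hydrogen bond to the aldehyde, which slows a second alkylation.

Step 12
Reactants: 19 2-hydroxy-6-(prop-2-en-1-yloxy)benzaldehyde
Product: 20 2-(prop-2-en-1-yloxy)-6-[(triisopropylsilyl)oxy]benzaldehyde
Conditions: TIPSOTf (1.2 equiv), 2,6-lutidine, CH2Cl2, 0 °C
Reagents that add atoms: triisopropylsilyl trifluoromethanesulfonate, CC(C)[Si](C(C)C)(C(C)C)OS(=O)(=O)C(F)(F)F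
Why: Silylation with a silyl triflate, reactive enough for the hydrogen-bonded phenol; the triisopropylsilyl ether should survive 180 °C, hydrazone formation and Pb(OAc)4 and leaves with fluoride at the end.

Step 13
Reactants: 20 2-(prop-2-en-1-yloxy)-6-[(triisopropylsilyl)oxy]benzaldehyde
Product: 22 2-hydroxy-3-(prop-2-en-1-yl)-6-[(triisopropylsilyl)oxy]benzaldehyde, via cyclohexadienone 21 (not isolated)
Conditions: 1,2-dichlorobenzene, 180 °C, Ar
Reagents that add atoms: none
Why: Aromatic Claisen rearrangement: the [3,3] shift goes to the only hydrogen-bearing ortho carbon and tautomerisation follows, so the allyl group ends next to the hydroxyl it sets free, which is the hydroxyl to be replaced in step 16.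

Step 14
Reactants: 22 2-hydroxy-3-(prop-2-en-1-yl)-6-[(triisopropylsilyl)oxy]benzaldehyde
Product: 23 2-hydroxy-3-(3-methylbut-2-en-1-yl)-6-[(triisopropylsilyl)oxy]benzaldehyde
Conditions: second-generation Grubbs catalyst RuCl2(=CHPh)(H2IMes)(PCy3) (5 mol%), 2-methylbut-2-ene/CH2Cl2, 40 °C
Reagents that add atoms: 2-methylbut-2-ene, CC=C(C)C
Why: Olefin cross-metathesis of the terminal allyl group with excess 2-methylbut-2-ene, the standard allyl-to-prenyl conversion, which tolerates the free phenol and the aldehyde.

Step 15
Reactants: 16 (3R)-3-(2-hydroxypropan-2-yl)-7-methyl-2,3-dihydro-1,4-benzodioxine-5-carbohydrazide; 23 2-hydroxy-3-(3-methylbut-2-en-1-yl)-6-[(triisopropylsilyl)oxy]benzaldehyde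
Product: 24 (3R)-N′-[(E)-{2-hydroxy-3-(3-methylbut-2-en-1-yl)-6-[(triisopropylsilyl)oxy]phenyl}methylidene]-3-(2-hydroxypropan-2-yl)-7-methyl-2,3-dihydro-1,4-benzodioxine-5-carbohydrazide
Conditions: EtOH, AcOH (cat.), 50 °C
Reagents that add atoms: none
Why: Acid-catalysed condensation of the acyl hydrazide with the aldehyde to the N-acylhydrazone, expected as the E isomer held by an O–H···N hydrogen bond.

Step 16
Reactants: 24 the N-acylhydrazone of step 15
Product: 25 2-[(3R)-3-(2-hydroxypropan-2-yl)-7-methyl-2,3-dihydro-1,4-benzodioxine-5-carbonyl]-3-(3-methylbut-2-en-1-yl)-6-[(triisopropylsilyl)oxy]benzaldehyde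
Conditions: Pb(OAc)4 (1.2 equiv), THF, 0 °C → rt, Ar
Reagents that add atoms: none
Why: Kotali reaction (Pb(OAc)4 oxidation of an ortho-hydroxyaryl N-acylhydrazone): oxidation at N–H, engagement of the neighbouring phenol oxygen, loss of N2 and oxygen-to-carbon migration of the aroyl group replace the ring A hydroxyl by the ring B carbonyl and return the hydrazone carbon as the aldehyde; the silyl ether ensures that only the hydroxyl next to the prenyl group can take part.

Step 17
Reactants: 25 the silyl-protected 2-aroylbenzaldehyde of step 16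
Product: 26 6-hydroxy-2-[(3R)-3-(2-hydroxypropan-2-yl)-7-methyl-2,3-dihydro-1,4-benzodioxine-5-carbonyl]-3-(3-methylbut-2-en-1-yl)benzaldehyde (target)
Conditions: TBAF (1.2 equiv), AcOH (1.2 equiv), THF, 0 °C
Reagents that add atoms: none
Why: Fluoride cleavage of the aryl silyl ether, buffered with acetic acid so that neither basic fluoride nor a free phenoxide acts on the 2-aroylbenzaldehyde.

## Compound list

1 | 5-methylsalicylic acid | Cc1ccc(O)c(C(=O)O)c1 | starting material
2 | 3-bromo-2-hydroxy-5-methylbenzoic acid | Cc1cc(Br)c(O)c(C(=O)O)c1 | intermediate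
3 | tert-butyl 3-bromo-2-hydroxy-5-methylbenzoate | Cc1cc(Br)c(O)c(C(=O)OC(C)(C)C)c1 | intermediate
4 | diethyl bromomalonate | CCOC(=O)C(Br)C(=O)OCC | starting material
5 | diethyl 2-[2-bromo-6-(tert-butoxycarbonyl)-4-methylphenoxy]propanedioate | CCOC(=O)C(Oc1c(Br)cc(C)cc1C(=O)OC(C)(C)C)C(=O)OCC | intermediate
6 | tert-butyl 3-bromo-2-[(1-ethoxy-3-hydroxy-1-oxopropan-2-yl)oxy]-5-methylbenzoate (racemic) | CCOC(=O)C(CO)Oc1c(Br)cc(C)cc1C(=O)OC(C)(C)C | intermediate (not isolated)
7 | tert-butyl 3-bromo-2-[(1,3-dihydroxypropan-2-yl)oxy]-5-methylbenzoate | CC(C)(C)OC(=O)c1cc(C)cc(Br)c1OC(CO)CO | intermediate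
8 | tert-butyl (3S)-3-(hydroxymethyl)-7-methyl-2,3-dihydro-1,4-benzodioxine-5-carboxylate | CC(C)(C)OC(=O)c1cc(C)cc2c1O[C@@H](CO)CO2 | intermediate
9 | tert-butyl (3R)-3-formyl-7-methyl-2,3-dihydro-1,4-benzodioxine-5-carboxylate | CC(C)(C)OC(=O)c1cc(C)cc2c1O[C@@H](C=O)CO2 | intermediate (not isolated)
10 | (2R)-8-(tert-butoxycarbonyl)-6-methyl-2,3-dihydro-1,4-benzodioxine-2-carboxylic acid | CC(C)(C)OC(=O)c1cc(C)cc2c1O[C@@H](C(=O)O)CO2 | intermediate
11 | 8-tert-butyl 2-methyl (2R)-6-methyl-2,3-dihydro-1,4-benzodioxine-2,8-dicarboxylate | CC(C)(C)OC(=O)c1cc(C)cc2c1O[C@@H](C(=O)OC)CO2 | intermediate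
12 | (3R)-3-(methoxycarbonyl)-7-methyl-2,3-dihydro-1,4-benzodioxine-5-carboxylic acid | OC(=O)c1cc(C)cc2c1O[C@@H](C(=O)OC)CO2 | intermediate
13 | (3R)-3-acetyl-7-methyl-2,3-dihydro-1,4-benzodioxine-5-carboxylic acid (present as its magnesium carboxylate) | OC(=O)c1cc(C)cc2c1O[C@@H](C(C)=O)CO2 | intermediate (not isolated)
14 | (3R)-3-(2-hydroxypropan-2-yl)-7-methyl-2,3-dihydro-1,4-benzodioxine-5-carboxylic acid | OC(=O)c1cc(C)cc2c1O[C@@H](C(C)(C)O)CO2 | intermediate
15 | [(3R)-3-(2-hydroxypropan-2-yl)-7-methyl-2,3-dihydro-1,4-benzodioxin-5-yl](1H-imidazol-1-yl)methanone | O=C(c1cc(C)cc2c1O[C@@H](C(C)(C)O)CO2)n1ccnc1 | intermediate (not isolated)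
16 | (3R)-3-(2-hydroxypropan-2-yl)-7-methyl-2,3-dihydro-1,4-benzodioxine-5-carbohydrazide | NNC(=O)c1cc(C)cc2c1O[C@@H](C(C)(C)O)CO2 | intermediate
17 | 2,6-dihydroxybenzaldehyde | O=Cc1c(O)cccc1O | starting material
18 | allyl bromide | C=CCBr | starting material
19 | 2-hydroxy-6-(prop-2-en-1-yloxy)benzaldehyde | O=Cc1c(O)cccc1OCC=C | intermediate
20 | 2-(prop-2-en-1-yloxy)-6-[(triisopropylsilyl)oxy]benzaldehyde | O=Cc1c(OCC=C)cccc1O[Si](C(C)C)(C(C)C)C(C)C | intermediate
21 | 6-oxo-5-(prop-2-en-1-yl)-2-[(triisopropylsilyl)oxy]cyclohexa-1,3-diene-1-carbaldehyde (racemic) | C=CCC1C=CC(O[Si](C(C)C)(C(C)C)C(C)C)=C(C=O)C1=O | intermediate (not isolated)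
22 | 2-hydroxy-3-(prop-2-en-1-yl)-6-[(triisopropylsilyl)oxy]benzaldehyde | C=CCc1ccc(O[Si](C(C)C)(C(C)C)C(C)C)c(C=O)c1O | intermediate
23 | 2-hydroxy-3-(3-methylbut-2-en-1-yl)-6-[(triisopropylsilyl)oxy]benzaldehyde | CC(C)=CCc1ccc(O[Si](C(C)C)(C(C)C)C(C)C)c(C=O)c1O | intermediate
24 | (3R)-N′-[(E)-{2-hydroxy-3-(3-methylbut-2-en-1-yl)-6-[(triisopropylsilyl)oxy]phenyl}methylidene]-3-(2-hydroxypropan-2-yl)-7-methyl-2,3-dihydro-1,4-benzodioxine-5-carbohydrazide | CC(C)=CCc1ccc(O[Si](C(C)C)(C(C)C)C(C)C)c(/C=N/NC(=O)c2cc(C)cc3c2O[C@@H](C(C)(C)O)CO3)c1O | intermediate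
25 | 2-[(3R)-3-(2-hydroxypropan-2-yl)-7-methyl-2,3-dihydro-1,4-benzodioxine-5-carbonyl]-3-(3-methylbut-2-en-1-yl)-6-[(triisopropylsilyl)oxy]benzaldehyde | CC(C)=CCc1ccc(O[Si](C(C)C)(C(C)C)C(C)C)c(C=O)c1C(=O)c1cc(C)cc2c1O[C@@H](C(C)(C)O)CO2 | intermediate
26 | 6-hydroxy-2-[(3R)-3-(2-hydroxypropan-2-yl)-7-methyl-2,3-dihydro-1,4-benzodioxine-5-carbonyl]-3-(3-methylbut-2-en-1-yl)benzaldehyde | CC(C)=CCc1ccc(O)c(C=O)c1C(=O)c1cc(C)cc2c1O[C@@H](C(C)(C)O)CO2 | target

## Step count and risks

Total step count: 17. Longest linear sequence: 13 steps (steps 1–10, then 15–17); the ring A branch (steps 11–14) joins at step 15.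

**Step 16 (Kotali reaction).** The aroyl group must migrate to a ring carbon that sits between the formyl-derived carbon and the prenyl CH2, so the oxygen-to-carbon transfer may stall. The aldehyde-derived acylhydrazone may instead be diverted into oxidative cyclisation to a 1,3,4-oxadiazole, and Pb(OAc)4 may also attack the prenyl double bond. The fallback replaces the oxidative rearrangement by a base-free thioester–boronate ketone synthesis; it sets out from 23 and 14 and comes back at 25. Phenol 23 would be converted with Tf2O/pyridine (CH2Cl2, 0 °C) into aryl triflate F1. Miyaura borylation of F1 (B2pin2, Pd(OAc)2, SPhos, KOAc, dioxane, 90 °C) should give pinacol boronate F2. Acid 14 would be activated with CDI as in step 10 and treated with thiophenol to give S-phenyl thioester F3. Liebeskind–Srogl coupling of F2 with F3 (Pd2(dba)3, tri(2-furyl)phosphine, CuTC, Cu(O2CC4H3S), monovalent copper, THF, 50 °C) should then deliver ketone 25, which is desilylated as in step 17.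

**Step 5 (key step).** The ester next to O6′ crowds the ligand pocket, so discrimination between the two enantiotopic arms may be poor. β-Hydride elimination from the palladium alkoxide may also compete and lead to hydrodebromination. The fallback gives up catalyst control for a resolution; it sets out from 7 and comes back at 8. Diol 7 would be cyclised without a chiral ligand by intramolecular Ullmann etherification (CuI, 1,10-phenanthroline, Cs2CO3, toluene, 110 °C) to racemic alcohol F4. Lipase-catalysed acetylation of F4 (Burkholderia cepacia lipase, vinyl acetate, tert-butyl methyl ether, rt) is expected to acylate one enantiomer. This is taken here to be the R alcohol, which gives acetate F5 and leaves the S alcohol 8 for step 6. Should the enzyme prefer the S alcohol, its acetate would be separated and methanolysed (K2CO3, MeOH) to 8.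

**Step 9 (Grignard addition with the free aryl acid).** After deprotonation the magnesium carboxylate may aggregate and slow both additions. α-Deprotonation of the ester or of ketone 13 can then compete, eroding the stereocentre or opening ring C by β-elimination of the aryloxide. The fallback sends the aryl carboxyl through the addition as its hindered tert-butyl ester and unmasks it afterwards; it sets out from 11 and comes back at 14. Diester 11 would be treated with MeMgBr (2.5 equiv, THF, −78 → −20 °C), which should add only to the activated methyl ester and give tert-butyl ester carbinol F6 in homogeneous solution. F6 would then be cleaved with 85% aqueous H3PO4 in toluene at rt, conditions mild enough for the tertiary alcohol, to give acid 14.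

## Further compounds

F1 | step 16 | 2-formyl-6-(3-methylbut-2-en-1-yl)-3-[(triisopropylsilyl)oxy]phenyl trifluoromethanesulfonate | CC(C)=CCc1ccc(O[Si](C(C)C)(C(C)C)C(C)C)c(C=O)c1OS(=O)(=O)C(F)(F)F
F2 | step 16 | 3-(3-methylbut-2-en-1-yl)-2-(4,4,5,5-tetramethyl-1,3,2-dioxaborolan-2-yl)-6-[(triisopropylsilyl)oxy]benzaldehyde | CC(C)=CCc1ccc(O[Si](C(C)C)(C(C)C)C(C)C)c(C=O)c1B1OC(C)(C)C(C)(C)O1
F3 | step 16 | S-phenyl (3R)-3-(2-hydroxypropan-2-yl)-7-methyl-2,3-dihydro-1,4-benzodioxine-5-carbothioate | O=C(Sc1ccccc1)c1cc(C)cc2c1O[C@@H](C(C)(C)O)CO2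
F4 | step 5 | racemic tert-butyl 3-(hydroxymethyl)-7-methyl-2,3-dihydro-1,4-benzodioxine-5-carboxylate | CC(C)(C)OC(=O)c1cc(C)cc2c1OC(CO)CO2
F5 | step 5 | tert-butyl (3S)-3-(acetoxymethyl)-7-methyl-2,3-dihydro-1,4-benzodioxine-5-carboxylate (acetate of the R alcohol; the descriptor changes on acetylation) | CC(C)(C)OC(=O)c1cc(C)cc2c1O[C@H](COC(C)=O)CO2
F6 | step 9 | tert-butyl (3R)-3-(2-hydroxypropan-2-yl)-7-methyl-2,3-dihydro-1,4-benzodioxine-5-carboxylate | CC(C)(C)OC(=O)c1cc(C)cc2c1O[C@@H](C(C)(C)O)CO2
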